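## The problem

The target is the 3-O-galloyl ester of a (2R,3S,4S)-flavan-3,4-diol. A chroman (ring C) is fused to a 5,7-dihydroxylated benzene (ring A) and carries a catechol (ring B) at C2, the galloyl ester on O3 and a free hydroxyl at C4. The three contiguous stereocentres are 2,3-trans and 3,4-cis. The cis pair C3/C4 is an erythro diol that can be bought as a cis-dioxolane; the C3 oxygen can then set the neighbouring C2 carbinol by 1,2-induction, and the configuration made at C2 has to match the steric course (inversion or retention) of the ring C closure. The C4–O bond is benzylic to an arene with oxygen donors in both ortho positions and the para position, so it ionises under acid (epimerisation, solvolysis, arylation by a second ring A) and is exposed during hydrogenolysis. The free polyphenol is sensitive to base and air, and the ester on O3 lies cis to a free hydroxyl and can migrate, so O3 must be acylated late and selectively beside O4. The feature that opens the chosen route is ring A itself: a 1,3,5-trioxygenated benzene whose only carbon substituent, C4 on C4a, lies between the oxygen-bearing carbons C5 and C8a and para to the oxygen on C7. This is the pattern formed when a 3-alkoxyvinylketene (supplying C6, C7, C8, C8a) meets a siloxyalkyne whose carbon terminus (C4a) carries the C4 chain and whose oxygen terminus becomes C5.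

## Retrosynthesis

**Unmasking and the ester.** Target 28 is traced to its hepta-O-benzyl ether 27 by cutting seven O–CH2Ph bonds, and 27 to cis-diol 24 plus acid chloride 26 (made in the flask from acid 25) by cutting the ester C–O bond at O3. The gallate comes last because no ester would survive the organolithium, hydride and fluoride steps, and because O3 is tied up with O4 until late. Benzyl ethers tolerate every earlier step and leave under neutral hydrogen. The forward acylation must prefer the equatorial O3 over the pseudoaxial O4, which is shielded by the peri substituent on C5; the hydrogenolysis must leave the C4–O bond alone.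

**Diol and O5.** Diol 24 comes from acetonide 23 (two acetal C–O bonds), and 23 from phenol 22 (the O–CH2Ph bond on O5). The acetonide is the part of the chiral pool that stays on; it keeps O3 and O4 silent and locked cis until ring C exists. The forward hydrolysis must cleave the acetal carbon–oxygen bonds faster than the C4–O bond ionises.

**Ring C.** Chroman 22 is opened at O1–C2 to triol 21. A C8a–O1 cut was the neighbour to weigh, but the annulation below delivers ring A as a phenol with O1 already on C8a, so O1 is the natural nucleophile and no aryl halide is needed. The closure is an SN2 etherification with inversion, so C2 in 21 must be the epimer of C2 in the target. The two phenolic hydroxyls of 21 flank the chain symmetrically, so either gives the same chroman. Triol 21 comes from 20 by cutting two O–Si bonds.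

**Ring A (key disconnection).** Phenol 20 is cut at C4a–C8a, C5–C6 and C8–C8a into siloxyalkyne 13 and cyclobutenone 15. The alternative of adding a ready-made phloroglucinol ring as an aryl metal to a C4 carbonyl would create C4 as a new stereocentre at the most ionisable position and would need metalation between two oxygens. The annulation instead makes C4 benzylic only when ring A appears, under neutral thermal conditions, and fixes the oxygen pattern by its mechanism. The precursor loses a whole ring and becomes an acyclic alkyne plus a four-carbon unit. The forward reaction needs only regiocontrol and thermal tolerance of the silyl ethers and the dioxolane.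

**Cyclobutenone.** Compound 15 comes from commercial 3-ethoxycyclobutenone 14 by exchanging the ethyl for a benzyl group, since the ether on O7 must be removable at the end.

**Siloxyalkyne and C2.** Siloxyalkyne 13 is cut at the alkyne C–O bond and the O–Si bond to terminal alkyne 10, which is the silyl ether of carbinol 9. The syn carbinol 9 comes from ketone 8 by cutting the C2–H bond. Direct Felkin addition of the aryl Grignard reagent 6 to aldehyde 4 would favour the anti carbinol, which is wrong for an inverting closure, whereas Felkin delivery of hydride to ketone 8 gives the syn isomer. Ketone 8 is therefore reached from the carbinol mixture 7, made from aldehyde 4 and bromide 5 (through 6) by forming the C2–C1' bond.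

**Chiral pool.** Aldehyde 4 comes from alkynol 3, and 3 from lactol 2 by a one-carbon homologation that turns the lactol carbon into the alkyne carbon (later C4a). Lactol 2 comes from D-lactone 1. In this orientation the lactone carbonyl end becomes the arene end and the CH2O end becomes C2, which is the assignment that gives the (3S,4S) series from the D-lactone.

## Roads not taken

**Alternative 1:** ring C by ortho-quinone methide cycloaddition. The cut removes O1–C2 and C3–C4 together. In the forward step a chiral phosphoric acid would ionise 3,5-bis(benzyloxy)-2-[bis(benzyloxy)methyl]phenol A2 to an α-benzyloxy ortho-quinone methide, which would add across the E double bond of the enol gallate A3 to give A1, the fully benzylated target with a benzyl ether on O4.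
- Merits: this is by far the shortest road; it sets all three stereocentres in one step and brings the gallate with it, so the O3/O4 differentiation disappears. In step count the chosen plan cannot compete.
- Weak points: enol esters are poor 2π partners for ortho-quinone methides. The E geometry secures only the 2,3-trans relation; the 3,4-cis relation and the absolute configuration would rest on endo/exo and facial control by the catalyst on a substrate pair for which this has not been shown. The acid that releases the quinone methide can also re-ionise the 4-alkoxy product A1. The final hydrogenolysis must choose between two benzylic C–O bonds on the same oxygen at C4.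
- Comparison: the chosen plan is much longer, but every stereocentre in it comes from the chiral pool or from a well-understood substrate-controlled step.

**Alternative 2:** ring C by pinacol closure across C3–C4. In the forward step SmI2 would form the ketyl of the aryl aldehyde in dialdehyde A5, which would add to the aliphatic aldehyde and give cis-diol A4, identical with 24.
- Merits: A4 joins the chosen end-game directly, the route is several steps shorter, and it has no acetonide, so the acid step that the chosen plan must survive is absent. In these respects it is better.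
- Weak points: C2 of A5 is an α-aryl, α-aryloxy aldehyde carbon. It is the only source of absolute configuration and it enolises very easily. A samarium ketyl next to an aryloxy group can expel the phenoxide, which would cut the tether. The 2,3-trans relation would rest on one labile centre.
- Comparison: the chosen plan has configurational security to set against this. C3 and C4 are purchased, and C2 is formed when it is not next to a carbonyl group.

**Alternative 3:** ring C closed at the aryl–oxygen bond. The cut is C8a–O1. In the forward step CuI, a phenanthroline ligand and Cs2CO3 would couple the C2 hydroxyl of bromo alcohol A7 with its ortho bromide to give A6, identical with 23.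
- Merits: the closure goes with retention, so the anti carbinol that Felkin addition of an aryl metal gives directly could be used and the oxidation–reduction pair would be saved. Ring A is bought, not built. The route is probably shorter than the chosen one and it avoids an SN2 reaction at an electron-rich benzylic carbon.
- Weak points: an electron-rich bromide with an ortho substituent is a poor partner for copper-mediated etherification with a secondary benzylic alcohol. Hot carbonate base invites oxidation or epimerisation at C2. A7 itself needs the C4–C4a bond to be made either with an ortho-bromo aryl metal (prone to aryne formation) or by late bromination with a regiochemical question, and it needs C4 to be set as a new stereocentre at the ionisable position.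
- Comparison: in the chosen plan the C4–C4a bond is already present in the alkyne, the oxygen pattern of ring A follows from the annulation mechanism, and ring C closes without metal at room temperature.

Key step: step 10

Assumption: 3,4,5-tris(benzyloxy)benzoic acid 25, the tri-O-benzyl ether of gallic acid, is taken as a purchased starting material.
Assumption: lactol 2 and carbinol 7 are used as mixtures at the one centre that the following step removes.

## Route

Step 1
Reactants: 1 2,3-O-isopropylidene-D-erythronolactone
Product: 2 2,3-O-isopropylidene-D-erythrose (furanose lactol; both anomers)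
Conditions: i-Bu2AlH, CH2Cl2, −78 °C
Reagents that add atoms: none
Why: Partial reduction of a γ-lactone by a dialkylaluminium hydride stops at the aluminium hemiacetal at low temperature; the two dioxolane stereocentres are not involved.

Step 2
Reactants: 2 2,3-O-isopropylidene-D-erythrose
Product: 3 [(4R,5S)-5-ethynyl-2,2-dimethyl-1,3-dioxolan-4-yl]methanol
Conditions: dimethyl (1-diazo-2-oxopropyl)phosphonate, K2CO3, MeOH, 0 °C → rt
Reagents that add atoms: dimethyl (1-diazo-2-oxopropyl)phosphonate, COP(=O)(OC)C(=[N+]=[N-])C(C)=O
Why: Seyferth–Gilbert homologation in the Ohira–Bestmann variant acts on the open hydroxy aldehyde form of the lactol; the former lactone carbon becomes the internal alkyne carbon (later C4a) and the freed primary alcohol is the later C2.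

Step 3
Reactants: 3 [(4R,5S)-5-ethynyl-2,2-dimethyl-1,3-dioxolan-4-yl]methanol
Product: 4 (4S,5S)-5-ethynyl-2,2-dimethyl-1,3-dioxolane-4-carbaldehyde
Conditions: Dess–Martin periodinane, CH2Cl2, 0 °C → rt; used crude
Reagents that add atoms: none
Why: Dess–Martin oxidation is neutral and fast, which should keep the epimerisable cis α-alkoxy aldehyde intact; the alkyne is inert.

Step 4
Reactants: 4 (4S,5S)-5-ethynyl-2,2-dimethyl-1,3-dioxolane-4-carbaldehyde; 5 4-bromo-1,2-bis(benzyloxy)benzene
Product: 7 [3,4-bis(benzyloxy)phenyl][(4R,5S)-5-ethynyl-2,2-dimethyl-1,3-dioxolan-4-yl]methanol (both carbinol epimers), via aryl Grignard reagent 6 (not isolated)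
Conditions: 5, Mg, THF, rt; then 4, THF, −78 → −40 °C
Reagents that add atoms: none
Why: Grignard addition to an aldehyde forms the C2–C1' bond; at low temperature addition should outrun deprotonation of the terminal alkyne, and the facial outcome does not matter because the next step removes this centre.

Step 5
Reactants: 7 [3,4-bis(benzyloxy)phenyl][(4R,5S)-5-ethynyl-2,2-dimethyl-1,3-dioxolan-4-yl]methanol
Product: 8 [3,4-bis(benzyloxy)phenyl][(4S,5S)-5-ethynyl-2,2-dimethyl-1,3-dioxolan-4-yl]methanone
Conditions: Dess–Martin periodinane, CH2Cl2, 0 °C → rt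
Reagents that add atoms: none
Why: Dess–Martin oxidation of a benzylic alcohol to the aryl ketone under neutral conditions, so the cis α-alkoxy centre next to the new carbonyl should not epimerise.

Step 6
Reactants: 8 [3,4-bis(benzyloxy)phenyl][(4S,5S)-5-ethynyl-2,2-dimethyl-1,3-dioxolan-4-yl]methanone
Product: 9 (S)-[3,4-bis(benzyloxy)phenyl][(4R,5S)-5-ethynyl-2,2-dimethyl-1,3-dioxolan-4-yl]methanol
Conditions: LiBH(s-Bu)3 (L-Selectride), THF, −78 °C
Reagents that add atoms: none
Why: Felkin–Anh reduction of an α-alkoxy ketone by a bulky, non-chelating hydride: the ring C–O bond stands anti to the incoming hydride, which passes the α-hydrogen, and this should give the syn (S) carbinol required for an inverting ring closure.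

Step 7
Reactants: 9 (S)-[3,4-bis(benzyloxy)phenyl][(4R,5S)-5-ethynyl-2,2-dimethyl-1,3-dioxolan-4-yl]methanol
Product: 10 {(S)-[3,4-bis(benzyloxy)phenyl][(4S,5S)-5-ethynyl-2,2-dimethyl-1,3-dioxolan-4-yl]methoxy}(tert-butyl)dimethylsilane
Conditions: t-BuMe2SiOTf, 2,6-lutidine, CH2Cl2, −78 → 0 °C
Reagents that add atoms: tert-butyldimethylsilyl trifluoromethanesulfonate, CC(C)(C)[Si](C)(C)OS(=O)(=O)C(F)(F)F
Why: Silylation of a hindered secondary alcohol with a silyl triflate and a hindered base; the ether removes the acidic proton before the acetylide is made and is later cleaved by the same fluoride that frees the phenol.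

Step 8
Reactants: 10 {(S)-[3,4-bis(benzyloxy)phenyl][(4S,5S)-5-ethynyl-2,2-dimethyl-1,3-dioxolan-4-yl]methoxy}(tert-butyl)dimethylsilane
Product: 13 tert-butyl{(S)-[3,4-bis(benzyloxy)phenyl][(4S,5S)-2,2-dimethyl-5-{[tri(propan-2-yl)silyl]oxyethynyl}-1,3-dioxolan-4-yl]methoxy}dimethylsilane, via lithium acetylide 11 (not isolated), via lithium ynolate 12 (not isolated)
Conditions: n-BuLi, THF, −78 °C; LiOO-t-Bu (from t-BuOOH, LiN(SiMe3)2), −78 → 0 °C; i-Pr3SiOTf, −78 °C
Reagents that add atoms: tert-butyl hydroperoxide (used as its lithium salt), CC(C)(C)OO; triisopropylsilyl trifluoromethanesulfonate, CC(C)[Si](OS(=O)(=O)C(F)(F)F)(C(C)C)C(C)C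
Why: Oxidation of a lithium acetylide by lithium tert-butyl peroxide (attack of the acetylide carbon on the peroxide oxygen) is an established route to ynolates, and the bulky silyl triflate traps the ynolate on oxygen to give the siloxyalkyne; no stereocentre is touched.

Step 9
Reactants: 14 3-ethoxycyclobut-2-en-1-one
Product: 15 3-(benzyloxy)cyclobut-2-en-1-one
Conditions: BnOH (excess), camphorsulfonic acid (cat.), toluene, 45 °C, reduced pressure (EtOH removed)
Reagents that add atoms: benzyl alcohol, OCc1ccccc1
Why: Acid-catalysed exchange of the alkoxy group of a vinylogous ester by addition–elimination at the β-carbon, driven by removal of the more volatile ethanol.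

Step 10
Reactants: 13 tert-butyl{(S)-[3,4-bis(benzyloxy)phenyl][(4S,5S)-2,2-dimethyl-5-{[tri(propan-2-yl)silyl]oxyethynyl}-1,3-dioxolan-4-yl]methoxy}dimethylsilane; 15 3-(benzyloxy)cyclobut-2-en-1-one
Product: 20 5-(benzyloxy)-2-[(4S,5S)-5-{(S)-[3,4-bis(benzyloxy)phenyl][(tert-butyldimethylsilyl)oxy]methyl}-2,2-dimethyl-1,3-dioxolan-4-yl]-3-[(triisopropylsilyl)oxy]phenol, via vinylketene 16 (not isolated), via cyclobutenone adduct 17 (not isolated), via dienylketene 18 (not isolated), via cyclohexadienone 19 (not isolated)
Conditions: 15 (excess), toluene, 80 → 110 °C, sealed vessel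
Reagents that add atoms: none
Why: This is a Danheiser benzannulation of a cyclobutenone with a siloxyalkyne, the closest known reaction type, here with an alkoxy group on the four-membered ring. Heat opens 15 by 4π electrocyclic ring opening to vinylketene 16, whose ketene C=C adds to the alkyne of 13 in a regioselective [2+2] cycloaddition: the nucleophilic alkyne carbon, the one that carries the dioxolane, bonds to the ketene carbonyl carbon and gives cyclobutenone 17 (C4a–C8a and C5–C6 formed). A second 4π opening gives dienylketene 18; only the isomer with the alkoxyvinyl group turned inward can go on, and because the opening is reversible the material should funnel through it. Ring A is closed by thermal 6π electrocyclisation of 18 (C8–C8a formed), and cyclohexadienone 19 tautomerises to phenol 20. No stereocentre is created, and the three existing ones are remote from every bond that changes in a medium without acid or base. The only selectivity needed is regiochemical, and the polarisation of the siloxyalkyne secures it: the chain carbon ends up between the silyloxy-bearing carbon and the carbon of the free phenol, with the benzyloxy group para to the chain.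

Step 11
Reactants: 20 5-(benzyloxy)-2-[(4S,5S)-5-{(S)-[3,4-bis(benzyloxy)phenyl][(tert-butyldimethylsilyl)oxy]methyl}-2,2-dimethyl-1,3-dioxolan-4-yl]-3-[(triisopropylsilyl)oxy]phenol
Product: 21 5-(benzyloxy)-2-[(4S,5R)-5-{(S)-[3,4-bis(benzyloxy)phenyl](hydroxy)methyl}-2,2-dimethyl-1,3-dioxolan-4-yl]benzene-1,3-diol
Conditions: n-Bu4NF, THF, 0 °C → rt
Reagents that add atoms: none
Why: Fluoride cleaves the aryl silyl ether quickly and the secondary alkyl silyl ether more slowly; the acetonide and benzyl ethers are inert, and the product has two equivalent phenolic hydroxyls beside the chain.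

Step 12
Reactants: 21 5-(benzyloxy)-2-[(4S,5R)-5-{(S)-[3,4-bis(benzyloxy)phenyl](hydroxy)methyl}-2,2-dimethyl-1,3-dioxolan-4-yl]benzene-1,3-diol
Product: 22 3,4-O-isopropylidene derivative of (2R,3S,4S)-7-(benzyloxy)-2-[3,4-bis(benzyloxy)phenyl]chromane-3,4,5-triol (5-OH free)
Conditions: PPh3, DIAD, THF (dilute), 0 °C → rt
Reagents that add atoms: none
Why: Intramolecular Mitsunobu etherification closes the six-membered ring C by SN2 attack of a phenol on the activated benzylic carbinol with inversion, turning the syn (S) carbinol into the 2,3-trans (2R) chroman; either phenol gives the same product, and any leakage through a C2 cation is expected to place the aryl group on the convex face, again trans to O3.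

Step 13
Reactants: 22 3,4-O-isopropylidene derivative of (2R,3S,4S)-7-(benzyloxy)-2-[3,4-bis(benzyloxy)phenyl]chromane-3,4,5-triol
Product: 23 3,4-O-isopropylidene derivative of (2R,3S,4S)-5,7-bis(benzyloxy)-2-[3,4-bis(benzyloxy)phenyl]chromane-3,4-diol
Conditions: BnBr, K2CO3, DMF, rt
Reagents that add atoms: benzyl bromide, BrCc1ccccc1
Why: Williamson benzylation of the one remaining phenol; it removes the free ortho hydroxyl that would make the C4–O bond still more labile.

Step 14
Reactants: 23 3,4-O-isopropylidene derivative of (2R,3S,4S)-5,7-bis(benzyloxy)-2-[3,4-bis(benzyloxy)phenyl]chromane-3,4-diol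
Product: 24 (2R,3S,4S)-5,7-bis(benzyloxy)-2-[3,4-bis(benzyloxy)phenyl]chromane-3,4-diol
Conditions: AcOH/H2O/THF (3:1:1), 40 °C, stopped at full conversion
Reagents that add atoms: none
Why: Acid-catalysed acetal hydrolysis through the tertiary oxocarbenium ion at the acetal carbon should be faster than heterolysis of the C4–O bond, which the adjacent C3 oxygen retards, so the cis-diol is expected with C4 unchanged.

Step 15
Reactants: 24 (2R,3S,4S)-5,7-bis(benzyloxy)-2-[3,4-bis(benzyloxy)phenyl]chromane-3,4-diol; 25 3,4,5-tris(benzyloxy)benzoic acid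
Product: 27 (2R,3S,4S)-5,7-bis(benzyloxy)-2-[3,4-bis(benzyloxy)phenyl]-4-hydroxychroman-3-yl 3,4,5-tris(benzyloxy)benzoate, via acid chloride 26 (not isolated)
Conditions: 25, (COCl)2, DMF (cat.), CH2Cl2, rt, evaporation; then 24, Me2SnCl2 (cat.), i-Pr2NEt, THF, 0 °C → rt
Reagents that add atoms: none
Why: Tin-catalysed regioselective monoacylation of a cis-1,2-diol: the tin binds both oxygens and the equatorial one is acylated, which here is O3; the pseudoaxial O4 is in addition shielded by the peri benzyloxy group on C5.

Step 16
Reactants: 27 (2R,3S,4S)-5,7-bis(benzyloxy)-2-[3,4-bis(benzyloxy)phenyl]-4-hydroxychroman-3-yl 3,4,5-tris(benzyloxy)benzoate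
Product: 28 (2R,3S,4S)-2-(3,4-dihydroxyphenyl)-4,5,7-trihydroxychroman-3-yl 3,4,5-trihydroxybenzoate
Conditions: H2 (1 atm), Pd(OH)2/C, THF/EtOAc, rt, stopped when debenzylation is complete
Reagents that add atoms: none
Why: Hydrogenolysis of aryl benzyl ethers is much faster than cleavage of a benzylic alcohol C–O bond in a neutral, aprotic medium, so all seven ethers should go while the ester, the C2–O1 bond and the C4 hydroxyl remain.

## Compound list

1 | 2,3-O-isopropylidene-D-erythronolactone | O=C1OC[C@H]2OC(C)(C)O[C@@H]12 | starting material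
2 | 2,3-O-isopropylidene-D-erythrose (lactol, both anomers) | OC1OC[C@H]2OC(C)(C)O[C@@H]12 | intermediate
3 | [(4R,5S)-5-ethynyl-2,2-dimethyl-1,3-dioxolan-4-yl]methanol | C#C[C@@H]1OC(C)(C)O[C@@H]1CO | intermediate
4 | (4S,5S)-5-ethynyl-2,2-dimethyl-1,3-dioxolane-4-carbaldehyde | C#C[C@@H]1OC(C)(C)O[C@@H]1C=O | intermediate
5 | 4-bromo-1,2-bis(benzyloxy)benzene | Brc1ccc(OCc2ccccc2)c(OCc2ccccc2)c1 | starting material
6 | [3,4-bis(benzyloxy)phenyl]magnesium bromide | Br[Mg]c1ccc(OCc2ccccc2)c(OCc2ccccc2)c1 | intermediate (not isolated)
7 | [3,4-bis(benzyloxy)phenyl][(4R,5S)-5-ethynyl-2,2-dimethyl-1,3-dioxolan-4-yl]methanol, both carbinol epimers | C#C[C@@H]1OC(C)(C)O[C@@H]1C(O)c1ccc(OCc2ccccc2)c(OCc2ccccc2)c1 | intermediate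
8 | [3,4-bis(benzyloxy)phenyl][(4S,5S)-5-ethynyl-2,2-dimethyl-1,3-dioxolan-4-yl]methanone | C#C[C@@H]1OC(C)(C)O[C@@H]1C(=O)c1ccc(OCc2ccccc2)c(OCc2ccccc2)c1 | intermediate
9 | (S)-[3,4-bis(benzyloxy)phenyl][(4R,5S)-5-ethynyl-2,2-dimethyl-1,3-dioxolan-4-yl]methanol | C#C[C@@H]1OC(C)(C)O[C@@H]1[C@@H](O)c1ccc(OCc2ccccc2)c(OCc2ccccc2)c1 | intermediate
10 | {(S)-[3,4-bis(benzyloxy)phenyl][(4S,5S)-5-ethynyl-2,2-dimethyl-1,3-dioxolan-4-yl]methoxy}(tert-butyl)dimethylsilane | C#C[C@@H]1OC(C)(C)O[C@@H]1[C@@H](O[Si](C)(C)C(C)(C)C)c1ccc(OCc2ccccc2)c(OCc2ccccc2)c1 | intermediate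
11 | lithium acetylide of 10 | [Li]C#C[C@@H]1OC(C)(C)O[C@@H]1[C@@H](O[Si](C)(C)C(C)(C)C)c1ccc(OCc2ccccc2)c(OCc2ccccc2)c1 | intermediate (not isolated)
12 | lithium ynolate derived from 11 (oxygen on the former terminal alkyne carbon) | [Li]OC#C[C@@H]1OC(C)(C)O[C@@H]1[C@@H](O[Si](C)(C)C(C)(C)C)c1ccc(OCc2ccccc2)c(OCc2ccccc2)c1 | intermediate (not isolated)
13 | tert-butyl{(S)-[3,4-bis(benzyloxy)phenyl][(4S,5S)-2,2-dimethyl-5-{[tri(propan-2-yl)silyl]oxyethynyl}-1,3-dioxolan-4-yl]methoxy}dimethylsilane | CC(C)[Si](OC#C[C@@H]1OC(C)(C)O[C@@H]1[C@@H](O[Si](C)(C)C(C)(C)C)c1ccc(OCc2ccccc2)c(OCc2ccccc2)c1)(C(C)C)C(C)C | intermediate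
14 | 3-ethoxycyclobut-2-en-1-one | CCOC1=CC(=O)C1 | starting material
15 | 3-(benzyloxy)cyclobut-2-en-1-one | O=C1C=C(OCc2ccccc2)C1 | intermediate
16 | 3-(benzyloxy)buta-1,3-dien-1-one (vinylketene) | C=C(OCc1ccccc1)C=C=O | intermediate (not isolated)
17 | 4-[1-(benzyloxy)ethenyl]-3-[(triisopropylsilyl)oxy]cyclobut-2-en-1-one carrying at C2 the (4S,5S)-dioxolanyl chain of 13, both C4 epimers | O=C1C(=C(O[Si](C(C)C)(C(C)C)C(C)C)C1C(=C)OCc1ccccc1)[C@@H]1OC(C)(C)O[C@@H]1[C@@H](O[Si](C)(C)C(C)(C)C)c1ccc(OCc2ccccc2)c(OCc2ccccc2)c1 | intermediate (not isolated)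
18 | 5-(benzyloxy)-3-[(triisopropylsilyl)oxy]hexa-1,3,5-trien-1-one carrying the same chain at C2, ketene carbon and alkoxyvinyl group cis on the C3=C4 bond (dienylketene) | O=C=C([C@@H]1OC(C)(C)O[C@@H]1[C@@H](O[Si](C)(C)C(C)(C)C)c1ccc(OCc2ccccc2)c(OCc2ccccc2)c1)/C(O[Si](C(C)C)(C(C)C)C(C)C)=C\C(=C)OCc1ccccc1 | intermediate (not isolated)
19 | 5-(benzyloxy)-3-[(triisopropylsilyl)oxy]cyclohexa-2,4-dien-1-one carrying the same chain at C2 | O=C1CC(OCc2ccccc2)=CC(O[Si](C(C)C)(C(C)C)C(C)C)=C1[C@@H]1OC(C)(C)O[C@@H]1[C@@H](O[Si](C)(C)C(C)(C)C)c1ccc(OCc2ccccc2)c(OCc2ccccc2)c1 | intermediate (not isolated)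
20 | 5-(benzyloxy)-2-[(4S,5S)-5-{(S)-[3,4-bis(benzyloxy)phenyl][(tert-butyldimethylsilyl)oxy]methyl}-2,2-dimethyl-1,3-dioxolan-4-yl]-3-[(triisopropylsilyl)oxy]phenol | Oc1cc(OCc2ccccc2)cc(O[Si](C(C)C)(C(C)C)C(C)C)c1[C@@H]1OC(C)(C)O[C@@H]1[C@@H](O[Si](C)(C)C(C)(C)C)c1ccc(OCc2ccccc2)c(OCc2ccccc2)c1 | intermediate
21 | 5-(benzyloxy)-2-[(4S,5R)-5-{(S)-[3,4-bis(benzyloxy)phenyl](hydroxy)methyl}-2,2-dimethyl-1,3-dioxolan-4-yl]benzene-1,3-diol | Oc1cc(OCc2ccccc2)cc(O)c1[C@@H]1OC(C)(C)O[C@@H]1[C@@H](O)c1ccc(OCc2ccccc2)c(OCc2ccccc2)c1 | intermediate
22 | 3,4-O-isopropylidene derivative of (2R,3S,4S)-7-(benzyloxy)-2-[3,4-bis(benzyloxy)phenyl]chromane-3,4,5-triol (5-OH free) | CC1(C)O[C@@H]2[C@@H](c3ccc(OCc4ccccc4)c(OCc4ccccc4)c3)Oc3cc(OCc4ccccc4)cc(O)c3[C@@H]2O1 | intermediate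
23 | 3,4-O-isopropylidene derivative of (2R,3S,4S)-5,7-bis(benzyloxy)-2-[3,4-bis(benzyloxy)phenyl]chromane-3,4-diol | CC1(C)O[C@@H]2[C@@H](c3ccc(OCc4ccccc4)c(OCc4ccccc4)c3)Oc3cc(OCc4ccccc4)cc(OCc4ccccc4)c3[C@@H]2O1 | intermediate
24 | (2R,3S,4S)-5,7-bis(benzyloxy)-2-[3,4-bis(benzyloxy)phenyl]chromane-3,4-diol | O[C@@H]1[C@@H](c2ccc(OCc3ccccc3)c(OCc3ccccc3)c2)Oc2cc(OCc3ccccc3)cc(OCc3ccccc3)c2[C@@H]1O | intermediate
25 | 3,4,5-tris(benzyloxy)benzoic acid | O=C(O)c1cc(OCc2ccccc2)c(OCc2ccccc2)c(OCc2ccccc2)c1 | starting material
26 | 3,4,5-tris(benzyloxy)benzoyl chloride | O=C(Cl)c1cc(OCc2ccccc2)c(OCc2ccccc2)c(OCc2ccccc2)c1 | intermediate (not isolated)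
27 | (2R,3S,4S)-5,7-bis(benzyloxy)-2-[3,4-bis(benzyloxy)phenyl]-4-hydroxychroman-3-yl 3,4,5-tris(benzyloxy)benzoate | O=C(O[C@@H]1[C@@H](c2ccc(OCc3ccccc3)c(OCc3ccccc3)c2)Oc2cc(OCc3ccccc3)cc(OCc3ccccc3)c2[C@@H]1O)c1cc(OCc2ccccc2)c(OCc2ccccc2)c(OCc2ccccc2)c1 | intermediate
28 | (2R,3S,4S)-2-(3,4-dihydroxyphenyl)-4,5,7-trihydroxychroman-3-yl 3,4,5-trihydroxybenzoate | O=C(O[C@@H]1[C@@H](c2ccc(O)c(O)c2)Oc2cc(O)cc(O)c2[C@@H]1O)c1cc(O)c(O)c(O)c1 | target

## Step count and least certain steps

Total step count: 16. Longest linear sequence: 15 steps (steps 1–8 from lactone 1, then steps 10–16); step 9 is the only step off this line.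

**Step 10 (key step).** The ring opening of the push–pull cyclobutenone 15 may be too slow below the temperature at which siloxyalkyne 13 suffers silyl migration to a silylketene. Vinylketene 16 may also be lost to dimerisation or to acylation of the product phenol before it meets the alkyne. The fallback generates 16 at or below room temperature by a different reaction. Phosphine-catalysed addition of benzyl alcohol to ethyl but-2-ynoate would give ethyl (E)-3-(benzyloxy)but-2-enoate F1, saponification the acid (E)-3-(benzyloxy)but-2-enoic acid F2, and oxalyl chloride the chloride (E)-3-(benzyloxy)but-2-enoyl chloride F3. Slow addition of F3 to 13 and triethylamine would form 16 by 1,4-dehydrochlorination in the presence of the alkyne, giving 17 by [2+2] addition; gentle warming would take 17 through 18 and 19. This fallback sets out from 13 and returns to the route at 20.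

**Step 9.** Acid-mediated hydrolysis or ring cleavage of the strained vinylogous ester may compete with alkoxy exchange, or the equilibrium may not be driven to completion. In the fallback, 14 is hydrolysed with dilute aqueous acid to cyclobutane-1,3-dione F4, whose acidic enol is O-benzylated with benzyl alcohol under Mitsunobu conditions. It sets out from 14 and returns at 15.

**Step 12.** The activated benzylic oxygen at the electron-rich C2 may ionise before the phenol attacks, leading to elimination or loss of stereochemical fidelity, or the second phenol may be alkylated intermolecularly. The fallback gives up the SN2 pathway and closes the ring under deliberately ionising, stereoconvergent conditions. Triol 21 would be treated at high dilution with a catalytic sulfonic acid in an anhydrous, non-nucleophilic ionising medium (CH2Cl2/hexafluoroisopropanol, low temperature), so that the C2 cation is captured by the neighbouring phenol with the aryl group on the convex face of the cis-fused dioxolane. The dioxolane keeps the C4 oxygen tethered, so a transient opening at C4 should be reversible. No new compound is made (F0); the fallback sets out from 21 and returns at 22.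

**Step 14.** Heterolysis of the benzylic C4–O bond may compete with acetal cleavage, with epimerisation at C4, capture by acetic acid or arylation of a second molecule. The fallback changes from kinetic protection of C4 to thermodynamic control: the hydrolysis is run in more dilute aqueous acid for longer so that C4 can equilibrate. The 3,4-trans epimer (2R,3S,4R)-5,7-bis(benzyloxy)-2-[3,4-bis(benzyloxy)phenyl]chromane-3,4-diol F5 is separated and resubmitted. The pseudoaxial hydroxyl of the 3,4-cis diol avoids the peri substituent on C5, and 2,3-trans-flavan-3,4-diols of this type are expected to drift toward the 3,4-cis isomer in dilute acid. It sets out from 23 and returns at 24.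

**Step 15.** Discrimination between O3 and O4 may be insufficient, or a second acylation may follow the first. The fallback uses thermodynamic control. The regioisomer (2R,3R,4S)-5,7-bis(benzyloxy)-2-[3,4-bis(benzyloxy)phenyl]-3-hydroxychroman-4-yl 3,4,5-tris(benzyloxy)benzoate F6 would be isolated and equilibrated by base-mediated 1,2-acyl shift across the cis-diol (catalytic amidine base in CH2Cl2). This should favour the equatorial, unhindered O3 ester. It sets out from 24 and returns at 27.

**Step 16.** Hydrogenolytic cleavage of the benzylic C4–O bond may set in once the ring A phenols are free, or traces of acid in the catalyst may cause solvolysis at C4. In the fallback O4 is masked first: t-BuMe2SiOTf and 2,6-lutidine would give the 4-O-(tert-butyldimethylsilyl) ether of 27 F7, a poorer leaving group at C4. Hydrogenolysis in THF/EtOAc would give the 4-O-(tert-butyldimethylsilyl) ether of 28 F8, and fluoride buffered with acetic acid would remove the silyl group. It sets out from 27 and returns at 28.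

## Further compounds

F1 | step 10 | ethyl (E)-3-(benzyloxy)but-2-enoate | CCOC(=O)/C=C(\C)OCc1ccccc1
F2 | step 10 | (E)-3-(benzyloxy)but-2-enoic acid | OC(=O)/C=C(\C)OCc1ccccc1
F3 | step 10 | (E)-3-(benzyloxy)but-2-enoyl chloride | ClC(=O)/C=C(\C)OCc1ccccc1
F4 | step 9 | cyclobutane-1,3-dione | O=C1CC(=O)C1
F0 | step 12 | none | none
F5 | step 14 | (2R,3S,4R)-5,7-bis(benzyloxy)-2-[3,4-bis(benzyloxy)phenyl]chromane-3,4-diol | O[C@@H]1[C@@H](c2ccc(OCc3ccccc3)c(OCc3ccccc3)c2)Oc2cc(OCc3ccccc3)cc(OCc3ccccc3)c2[C@H]1O
F6 | step 15 | (2R,3R,4S)-5,7-bis(benzyloxy)-2-[3,4-bis(benzyloxy)phenyl]-3-hydroxychroman-4-yl 3,4,5-tris(benzyloxy)benzoate | O[C@@H]1[C@@H](c2ccc(OCc3ccccc3)c(OCc3ccccc3)c2)Oc2cc(OCc3ccccc3)cc(OCc3ccccc3)c2[C@@H]1OC(=O)c1cc(OCc2ccccc2)c(OCc2ccccc2)c(OCc2ccccc2)c1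
F7 | step 16 | 4-O-(tert-butyldimethylsilyl) ether of 27 | O=C(O[C@@H]1[C@@H](c2ccc(OCc3ccccc3)c(OCc3ccccc3)c2)Oc2cc(OCc3ccccc3)cc(OCc3ccccc3)c2[C@@H]1O[Si](C)(C)C(C)(C)C)c1cc(OCc2ccccc2)c(OCc2ccccc2)c(OCc2ccccc2)c1
F8 | step 16 | 4-O-(tert-butyldimethylsilyl) ether of 28 | O=C(O[C@@H]1[C@@H](c2ccc(O)c(O)c2)Oc2cc(O)cc(O)c2[C@@H]1O[Si](C)(C)C(C)(C)C)c1cc(O)c(O)c(O)c1
A1 | alternative 1 | (2R,3S,4S)-4,5,7-tris(benzyloxy)-2-[3,4-bis(benzyloxy)phenyl]chroman-3-yl 3,4,5-tris(benzyloxy)benzoate | O=C(O[C@@H]1[C@@H](c2ccc(OCc3ccccc3)c(OCc3ccccc3)c2)Oc2cc(OCc3ccccc3)cc(OCc3ccccc3)c2[C@@H]1OCc1ccccc1)c1cc(OCc2ccccc2)c(OCc2ccccc2)c(OCc2ccccc2)c1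
A2 | alternative 1 | 3,5-bis(benzyloxy)-2-[bis(benzyloxy)methyl]phenol | Oc1cc(OCc2ccccc2)cc(OCc2ccccc2)c1C(OCc1ccccc1)OCc1ccccc1
A3 | alternative 1 | (E)-2-[3,4-bis(benzyloxy)phenyl]ethenyl 3,4,5-tris(benzyloxy)benzoate | O=C(O/C=C/c1ccc(OCc2ccccc2)c(OCc2ccccc2)c1)c1cc(OCc2ccccc2)c(OCc2ccccc2)c(OCc2ccccc2)c1
A4 | alternative 2 | (2R,3S,4S)-5,7-bis(benzyloxy)-2-[3,4-bis(benzyloxy)phenyl]chromane-3,4-diol | O[C@@H]1[C@@H](c2ccc(OCc3ccccc3)c(OCc3ccccc3)c2)Oc2cc(OCc3ccccc3)cc(OCc3ccccc3)c2[C@@H]1O
A5 | alternative 2 | (R)-2-[3,5-bis(benzyloxy)-2-formylphenoxy]-2-[3,4-bis(benzyloxy)phenyl]acetaldehyde | O=C[C@H](Oc1cc(OCc2ccccc2)cc(OCc2ccccc2)c1C=O)c1ccc(OCc2ccccc2)c(OCc2ccccc2)c1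
A6 | alternative 3 | 3,4-O-isopropylidene derivative of (2R,3S,4S)-5,7-bis(benzyloxy)-2-[3,4-bis(benzyloxy)phenyl]chromane-3,4-diol | CC1(C)O[C@@H]2[C@@H](c3ccc(OCc4ccccc4)c(OCc4ccccc4)c3)Oc3cc(OCc4ccccc4)cc(OCc4ccccc4)c3[C@@H]2O1
A7 | alternative 3 | (R)-[3,4-bis(benzyloxy)phenyl]{(4R,5S)-5-[2,4-bis(benzyloxy)-6-bromophenyl]-2,2-dimethyl-1,3-dioxolan-4-yl}methanol | Brc1cc(OCc2ccccc2)cc(OCc2ccccc2)c1[C@@H]1OC(C)(C)O[C@@H]1[C@H](O)c1ccc(OCc2ccccc2)c(OCc2ccccc2)c1
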